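**Plan**
- Retrosynthesis: the C5 O–CH3 bond is cut last (chelation-directed demethylation). Ring A is then cut at C4a–C5 and C8–C8a, giving nitropyranone 10 and silyloxydiene 13.
- Enabling feature: ring A is a phloroglucinol-type ring. Its C5–C6–C7–C8 unit, oxygenated at C5 and C7, is a 1,1,3-trioxygenated butadiene; the fusion bond C4a–C8a is a C=C bond of a 4-pyranone (ring C), made dienophilic by a nitro group on the future C4a that later leaves as nitrous acid.
- Pyranone 10 is cut at its ring oxygen and its two ring CH carbons back to nitroketone 8. This is cut at CO–CH2NO2 (arylacetic acid 5 plus nitromethane 6) and at aryl–CH2 (lithiated 1 plus ethylene oxide).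
- Forward: ring B is bought as 1 and the nitroketone chain is attached (steps 1–3). Ring C is closed (step 4), the diene is made separately (steps 5–6), ring A is annulated (step 7) and the 5-hydroxyl is unmasked (step 8).
- Stereochemistry: the target has no stereocentre and no stereogenic double bond; the two sp3 centres of the cycloadduct are transient.

Key step: step 7

Assumption: chromone numbering (O1, C2, C3, C4, C4a, C5–C8, C8a) is used throughout, also for the atoms of 10 and 14 that become these positions. 1,2,3,5-Tetramethoxybenzene, 1,1-dimethoxyethene, nitromethane, ethylene oxide (THF solution) and DMF-DMA are taken as purchased.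

**Route**

Step 1
Reactants: 1 1,2,3,5-tetramethoxybenzene
Product: 3 2-(2,3,4,6-tetramethoxyphenyl)ethanol, via aryllithium 2 (not isolated)
Conditions: n-BuLi, TMEDA, THF, 0 °C → rt; ethylene oxide (THF solution), −20 °C → rt; H2O
Reagents that add atoms: ethylene oxide, C1CO1
Why: Directed ortho-metalation: the two ring C–H positions of 1 are equivalent and each lies between two methoxy groups, so n-BuLi should give a single aryllithium, which opens ethylene oxide at carbon and installs the two-carbon chain with the 2,3,4,6-tetramethoxy pattern already fixed.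

Step 2
Reactants: 3 2-(2,3,4,6-tetramethoxyphenyl)ethanol
Product: 5 2-(2,3,4,6-tetramethoxyphenyl)acetic acid, via arylacetaldehyde 4 (not isolated)
Conditions: TEMPO (cat.), PhI(OAc)2 (2.2 equiv), MeCN/H2O 1:1, rt
Reagents that add atoms: water, O
Why: Oxoammonium (TEMPO) oxidation with PhI(OAc)2 as terminal oxidant in aqueous acetonitrile takes a primary alcohol through the aldehyde hydrate to the acid under chlorine-free, near-neutral conditions, which should spare the electron-rich tetramethoxyarene from chlorination or oxidative demethylation.

Step 3
Reactants: 5 2-(2,3,4,6-tetramethoxyphenyl)acetic acid; 6 nitromethane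
Product: 8 1-nitro-3-(2,3,4,6-tetramethoxyphenyl)propan-2-one, via acyl imidazolide 7 (not isolated)
Conditions: CDI, THF, rt; then added to preformed MeNO2/KOtBu, THF/DMSO, 0 °C → rt; cold 1 M HCl
Reagents that add atoms: none
Why: C-acylation of a nitronate by an acyl imidazolide: the nitronate formed from MeNO2 and KOtBu attacks the imidazolide, and the more acidic α-nitro ketone formed is deprotonated at once by further nitronate, which protects it from a second acylation until the acidic quench.

Step 4
Reactants: 8 1-nitro-3-(2,3,4,6-tetramethoxyphenyl)propan-2-one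
Product: 10 3-nitro-5-(2,3,4,6-tetramethoxyphenyl)-4H-pyran-4-one, via bis-enaminone 9 (not isolated)
Conditions: DMF-DMA (excess), toluene, 90 °C; evaporate; 2 M HCl, THF, rt
Reagents that add atoms: N,N-dimethylformamide dimethyl acetal, COC(OC)N(C)C; water, O
Why: Aminomethylenation with DMF-DMA should occur at both CH2 groups flanking the ketone, and aqueous acid then hydrolyses one enamine to an enol that displaces dimethylamine from the other by addition–elimination, the same enaminone ring closure that turns 2-hydroxy-ω-nitroacetophenones into 3-nitrochromones and 1,3-diarylacetones into 3,5-diaryl-4-pyranones.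

Step 5
Reactants: 11 1,1-dimethoxyethene
Product: 12 4,4-dimethoxybut-3-en-2-one
Conditions: AcCl, Et3N, Et2O, 0 °C → rt
Reagents that add atoms: acetyl chloride, CC(=O)Cl
Why: C-acylation of a ketene acetal: the nucleophilic CH2 carbon of 11 attacks acetyl chloride and Et3N removes the proton from the resulting dialkoxycarbenium ion before chloride can dealkylate it, giving the push–pull enone.

Step 6
Reactants: 12 4,4-dimethoxybut-3-en-2-one
Product: 13 1,1-dimethoxy-3-(trimethylsilyloxy)buta-1,3-diene
Conditions: TMSOTf, Et3N, Et2O, 0 °C; distilled and used at once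
Reagents that add atoms: trimethylsilyl trifluoromethanesulfonate, C[Si](C)(C)OS(=O)(=O)C(F)(F)F
Why: Soft enolisation (TMSOTf/Et3N) of the methyl ketone, whose CH3 group holds the only enolisable hydrogens, should give the cross-conjugated 2-silyloxydiene without regiochemical ambiguity.

Step 7
Reactants: 10 3-nitro-5-(2,3,4,6-tetramethoxyphenyl)-4H-pyran-4-one; 13 1,1-dimethoxy-3-(trimethylsilyloxy)buta-1,3-diene
Product: 16 7-hydroxy-5-methoxy-3-(2,3,4,6-tetramethoxyphenyl)-4H-chromen-4-one, via cycloadduct 14 (not isolated), via silyl ether 15 (not isolated)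
Conditions: 13 (2–3 equiv), toluene, rt → 90 °C (sealed tube, argon); then 1 M HCl, THF, rt
Reagents that add atoms: none
Why: Proposed new method: the nitro-bearing C=C bond of 10 has the nitro group and the C4 carbonyl on the future C4a and the ring oxygen on the future C8a, so C8a is the electrophilic β-carbon of a push–pull nitroalkene and is attacked by the CH2 terminus of 13 (its most nucleophilic carbon) while the ketene-acetal carbon bonds to C4a in a concerted, asynchronous, normal-electron-demand Diels–Alder reaction. The cis-fused adduct 14 should then lose nitrous acid across C4a–C8a on heating and methanol from the C5 ketal by 1,4-elimination to give the aromatic silyl ether 15, and dilute acid frees the 7-hydroxyl. The closest known reaction type is the Diels–Alder reaction of 3-nitrochromones and other nitro-heteroarenes with Danishefsky-type silyloxydienes followed by thermal extrusion of nitrous acid, together with the annulation of haloquinones by this same diene; a monocyclic 3-nitro-4-pyranone has not been used in this way. Ring A is closed by an intermolecular [4+2] annulation in which both new bonds (C4a–C5 and C8–C8a) arise in one cycloaddition event, and aromatisation makes the sequence irreversible. No stereocentre survives: the two sp3 centres of 14 are set cis by the suprafacial addition and are erased on aromatisation. The step needs regioselectivity, secured by the match of the diene CH2 terminus with the nitroalkene β-carbon, and site selectivity between the two ring C=C bonds, secured because only the nitro-bearing one is doubly activated while the other carries the twisted, electron-rich aryl group.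

Step 8
Reactants: 16 7-hydroxy-5-methoxy-3-(2,3,4,6-tetramethoxyphenyl)-4H-chromen-4-one
Product: 17 5,7-dihydroxy-3-(2,3,4,6-tetramethoxyphenyl)-4H-chromen-4-one
Conditions: BCl3 (3 equiv), CH2Cl2, −78 → 0 °C; then H2O
Reagents that add atoms: none
Why: Chelation-controlled ether cleavage: BCl3 binds the C4 carbonyl and the peri 5-methoxy oxygen in a six-membered chelate and chloride removes that methyl group at low temperature, while the four methoxy groups of ring B, which cannot form such a chelate, should remain intact.

**Compound list**

1 | 1,2,3,5-tetramethoxybenzene | COc1cc(OC)c(OC)c(OC)c1 | starting material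
2 | (2,3,4,6-tetramethoxyphenyl)lithium | [Li]c1c(OC)cc(OC)c(OC)c1OC | intermediate (not isolated)
3 | 2-(2,3,4,6-tetramethoxyphenyl)ethanol | OCCc1c(OC)cc(OC)c(OC)c1OC | intermediate
4 | 2-(2,3,4,6-tetramethoxyphenyl)acetaldehyde | O=CCc1c(OC)cc(OC)c(OC)c1OC | intermediate (not isolated)
5 | 2-(2,3,4,6-tetramethoxyphenyl)acetic acid | OC(=O)Cc1c(OC)cc(OC)c(OC)c1OC | intermediate
6 | nitromethane | C[N+](=O)[O-] | starting material
7 | 1-(1H-imidazol-1-yl)-2-(2,3,4,6-tetramethoxyphenyl)ethanone | O=C(Cc1c(OC)cc(OC)c(OC)c1OC)n1ccnc1 | intermediate (not isolated)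
8 | 1-nitro-3-(2,3,4,6-tetramethoxyphenyl)propan-2-one | O=C(C[N+](=O)[O-])Cc1c(OC)cc(OC)c(OC)c1OC | intermediate
9 | 1,5-bis(dimethylamino)-2-nitro-4-(2,3,4,6-tetramethoxyphenyl)penta-1,4-dien-3-one (push–pull C=C bonds, configurationally labile, geometry not assigned) | CN(C)C=C(c1c(OC)cc(OC)c(OC)c1OC)C(=O)C(=CN(C)C)[N+](=O)[O-] | intermediate (not isolated)
10 | 3-nitro-5-(2,3,4,6-tetramethoxyphenyl)-4H-pyran-4-one | O=c1c([N+](=O)[O-])cocc1-c1c(OC)cc(OC)c(OC)c1OC | intermediate
11 | 1,1-dimethoxyethene | C=C(OC)OC | starting material
12 | 4,4-dimethoxybut-3-en-2-one | CC(=O)C=C(OC)OC | intermediate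
13 | 1,1-dimethoxy-3-(trimethylsilyloxy)buta-1,3-diene | COC(OC)=CC(=C)O[Si](C)(C)C | intermediate
14 | 5,5-dimethoxy-4a-nitro-3-(2,3,4,6-tetramethoxyphenyl)-7-(trimethylsilyloxy)-4a,5,8,8a-tetrahydro-4H-chromen-4-one (racemic, cis ring fusion, 4a-NO2 and 8a-H on the same face; one enantiomer drawn) | O=C1C(-c3c(OC)cc(OC)c(OC)c3OC)=CO[C@@H]2CC(O[Si](C)(C)C)=CC(OC)(OC)[C@]12[N+](=O)[O-] | intermediate (not isolated)
15 | 5-methoxy-3-(2,3,4,6-tetramethoxyphenyl)-7-(trimethylsilyloxy)-4H-chromen-4-one | COc1cc(O[Si](C)(C)C)cc2occ(-c3c(OC)cc(OC)c(OC)c3OC)c(=O)c12 | intermediate (not isolated)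
16 | 7-hydroxy-5-methoxy-3-(2,3,4,6-tetramethoxyphenyl)-4H-chromen-4-one | COc1cc(O)cc2occ(-c3c(OC)cc(OC)c(OC)c3OC)c(=O)c12 | intermediate
17 | 5,7-dihydroxy-3-(2,3,4,6-tetramethoxyphenyl)-4H-chromen-4-one | COc1cc(OC)c(-c2coc3cc(O)cc(O)c3c2=O)c(OC)c1OC | target

**Step count and risks**

Total step count: 8. Longest linear sequence: 6 steps (1, 2, 3, 4, 7, 8); the diene branch (steps 5 and 6) joins at step 7.

Steps most likely to fail:

1. Step 7 (proposed new method). The diene may add stepwise, and the nitronate so formed may expel the ring oxygen and open the pyranone. The released nitrous acid may also consume the diene, or the extrusion of nitrous acid may stall at the adduct stage. The fallback uses known chemistry and gives up the cycloaddition. It sets out from acid 5: Friedel–Crafts acylation of phloroglucinol with 5 in BF3·OEt2 at 80–90 °C should give the deoxybenzoin 1-(2,4,6-trihydroxyphenyl)-2-(2,3,4,6-tetramethoxyphenyl)ethanone F1. Treatment of F1 with DMF, BF3·OEt2 and MeSO2Cl at about 70 °C (one-carbon insertion and closure of ring C, the classical deoxybenzoin route to 5,7-dihydroxyisoflavones) should give the target directly. The fallback comes back to the route at 17.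

2. Step 4. Methoxide or dimethylamine released from DMF-DMA may cleave the α-nitro ketone by acyl cleavage, and condensation at the hindered benzylic CH2 may stay incomplete. The fallback sets out from acid 5 and never exposes a free α-nitro ketone. Oxalyl chloride with catalytic DMF in CH2Cl2 should give 2-(2,3,4,6-tetramethoxyphenyl)acetyl chloride F2. C-acylation of commercial (E)-N,N-dimethyl-2-nitroethenamine with F2 (pyridine, CH2Cl2, 0 °C) should give 1-(dimethylamino)-2-nitro-4-(2,3,4,6-tetramethoxyphenyl)but-1-en-3-one F3, in which the nitro side is already an enaminone. A single condensation of F3 with DMF-DMA at the benzylic CH2 then gives bis-enaminone 9, and the aqueous acid closure returns the route at 10.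

3. Step 3. The nitronate may be acylated on oxygen, or the enolisable acyl imidazolide may form a ketene and self-condense under the basic conditions. The fallback sets out from alcohol 3. Dess–Martin periodinane (CH2Cl2, NaHCO3) should give aldehyde 4, isolated in this case. A Henry addition of nitromethane 6 (catalytic Et3N or KF, iPrOH) should give racemic 1-nitro-3-(2,3,4,6-tetramethoxyphenyl)propan-2-ol F4. A second Dess–Martin oxidation of F4 comes back to the route at 8.

**Further compounds**

F1 | step 7 | 1-(2,4,6-trihydroxyphenyl)-2-(2,3,4,6-tetramethoxyphenyl)ethanone | O=C(Cc1c(OC)cc(OC)c(OC)c1OC)c1c(O)cc(O)cc1O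
F2 | step 4 | 2-(2,3,4,6-tetramethoxyphenyl)acetyl chloride | O=C(Cl)Cc1c(OC)cc(OC)c(OC)c1OC
F3 | step 4 | 1-(dimethylamino)-2-nitro-4-(2,3,4,6-tetramethoxyphenyl)but-1-en-3-one (push–pull C=C bond, geometry labile and not assigned) | CN(C)C=C(C(=O)Cc1c(OC)cc(OC)c(OC)c1OC)[N+](=O)[O-]
F4 | step 3 | 1-nitro-3-(2,3,4,6-tetramethoxyphenyl)propan-2-ol (racemic) | OC(C[N+](=O)[O-])Cc1c(OC)cc(OC)c(OC)c1OC
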